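## Retrosynthetic overview

1. The target is a 3,3''-biflavanone whose unit A (5,7-dihydroxy) is 2,3-trans (2S,3R) and whose unit B (5-hydroxy-7-methoxy) is 2,3-cis (2''S,3''S). The last operation is removal of two benzyl ethers from unit A.
2. Ring C of unit B is opened by a retro-oxa-Michael reaction (the chalcone-to-flavanone step of biosynthesis) to a 2',6'-dihydroxychalcone carried on C3 of flavanone A.
3. Ring C of unit A is opened the same way to an α,α'-linked bichalcone. Its unit-B phenols are masked as allyl ethers, so the two rings close in a fixed order.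
4. The bichalcone comes from a double Claisen–Schmidt condensation of an unsymmetrical 1,4-diaryl-1,4-diketone with 4-methoxybenzaldehyde. The C3–C3'' bond is the central C–C bond of that diketone, made first by alkylating one acetophenone enolate with the α-iodo derivative of the other.
5. Ring order: ring C of unit A first (C2 set by catalyst, C3 trans by equilibration), then ring C of unit B (C2'' set by catalyst, C3'' cis by kinetic protonation).

Catalyst Q is 3-{[3,5-bis(trifluoromethyl)phenyl]amino}-4-{[(9R)-6'-methoxycinchonan-9-yl]amino}cyclobut-3-ene-1,2-dione, C32H28F6N4O3, the quinidine-derived bifunctional squaramide.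

Assumption: Q is taken as the pseudoenantiomer that gives the 2S series; if circular dichroism of compound 8 shows the opposite sense, the quinine-derived twin is used in step 4 with nothing else changed.

## Route

Step 1
Reactants: 1 1-(2,6-dihydroxy-4-methoxyphenyl)ethan-1-one
Product: 2 1-[2,6-bis(allyloxy)-4-methoxyphenyl]ethan-1-one
Conditions: allyl bromide (2.5 equiv), K2CO3 (3 equiv), DMF, 60 °C
Reagents that add atoms: allyl bromide, C=CCBr
Why: Williamson etherification of both ortho phenols blocks the two nucleophiles of unit B until step 5 and removes acidic protons before enolate chemistry.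

Step 2
Reactants: 2 1-[2,6-bis(allyloxy)-4-methoxyphenyl]ethan-1-one; 3 1-[2,4-bis(benzyloxy)-6-hydroxyphenyl]ethan-1-one
Product: 5 1-[2,4-bis(benzyloxy)-6-hydroxyphenyl]-4-[2,6-bis(allyloxy)-4-methoxyphenyl]butane-1,4-dione, via iodoketone 4 (not isolated)
Conditions: 2, LiN(SiMe3)2 (1.05 equiv), THF, −78 °C, cannulated into I2 (1.05 equiv), THF, −78 °C; then added to 3 (1.2 equiv) + LiN(SiMe3)2 (2.5 equiv), THF, −78 → −20 °C; AcOH quench
Reagents that add atoms: none
Why: Enolate iodination followed by SN2 alkylation with the phenoxide/enolate dianion of 3 gives only the cross-coupled 1,4-diketone, because only 2 is halogenated and only 3 is a carbon nucleophile, and the di-ortho-substituted carbonyl of 4 is too hindered for Darzens-type attack.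

Step 3
Reactants: 5 1-[2,4-bis(benzyloxy)-6-hydroxyphenyl]-4-[2,6-bis(allyloxy)-4-methoxyphenyl]butane-1,4-dione; 6 4-methoxybenzaldehyde
Product: 7 (2E,3E)-1-[2,4-bis(benzyloxy)-6-hydroxyphenyl]-4-[2,6-bis(allyloxy)-4-methoxyphenyl]-2,3-bis[(4-methoxyphenyl)methylidene]butane-1,4-dione
Conditions: 6 (3 equiv), KOH (50% aq, base catalyst), EtOH, 0 → 20 °C, 36 h, dark; cold 1 M HCl to pH 5
Reagents that add atoms: none
Why: Double Claisen–Schmidt aldol condensation at the only two enolisable CH2 groups gives the (E,E)-bichalcone, and under strong base unit A stays open as its phenoxide so no racemic flavanone is carried forward.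

Step 4
Reactants: 7 (2E,3E)-1-[2,4-bis(benzyloxy)-6-hydroxyphenyl]-4-[2,6-bis(allyloxy)-4-methoxyphenyl]-2,3-bis[(4-methoxyphenyl)methylidene]butane-1,4-dione
Product: 8 (2S,3R)-5,7-bis(benzyloxy)-3-{(1E)-3-[2,6-bis(allyloxy)-4-methoxyphenyl]-1-(4-methoxyphenyl)-3-oxoprop-1-en-2-yl}-2-(4-methoxyphenyl)chroman-4-one
Conditions: squaramide Q C32H28F6N4O3 (10 mol %), toluene, −20 °C, 48 h; then 20 °C, 12 h, dark
Reagents that add atoms: none
Why: Proposed new method: the only free phenol adds to its own enone in a chalcone-isomerase-like 6-endo oxa-Michael reaction, with the quinuclidine acting as base and the squaramide binding the carbonyls to set C2 as S, and the C3–H (α to the ketone and on a carbon attached to the second enone) then epimerises through the cross-conjugated dienolate to the more stable 2,3-trans (3R) isomer; the closest known reaction is the cinchona thiourea-catalysed asymmetric cyclisation of α-activated 2'-hydroxychalcones to flavanones.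

Step 5
Reactants: 8 (2S,3R)-5,7-bis(benzyloxy)-3-{(1E)-3-[2,6-bis(allyloxy)-4-methoxyphenyl]-1-(4-methoxyphenyl)-3-oxoprop-1-en-2-yl}-2-(4-methoxyphenyl)chroman-4-one
Product: 10 (2S,3R)-5,7-bis(benzyloxy)-3-[(2S,3S)-5-hydroxy-7-methoxy-2-(4-methoxyphenyl)-4-oxochroman-3-yl]-2-(4-methoxyphenyl)chroman-4-one, via deallylated chalcone 9 (not isolated)
Conditions: Pd(PPh3)4 (5 mol %), N-methylaniline (8 equiv), CH2Cl2, 20 °C, 1 h, dark; then toluene, −40 °C, quinidine- or quinine-derived squaramide C32H28F6N4O3 (20 mol %, whichever pseudoenantiomer leads to the 2''S series), 36 h; cold dilute HCl wash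
Reagents that add atoms: none
Why: Proposed new method: zerovalent-palladium allyl transfer to the weakly basic N-methylaniline frees the unit-B phenols without base-induced cyclisation, the squaramide then effects the second oxa-Michael closure to set C2'' as S, and the ring enolate, whose 2''-aryl group is forced pseudo-axial by allylic strain with the bulky C3'' substituent, is protonated at low temperature on the face anti to that aryl group to give the kinetic 2'',3''-cis (3''S) ring, which has no adjacent enone to acidify it and so does not equilibrate; the closest known reactions are kinetic protonation of 2,3-disubstituted chromanone enolates to cis products and the asymmetric oxa-Michael flavanone synthesis.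

Step 6
Reactants: 10 (2S,3R)-5,7-bis(benzyloxy)-3-[(2S,3S)-5-hydroxy-7-methoxy-2-(4-methoxyphenyl)-4-oxochroman-3-yl]-2-(4-methoxyphenyl)chroman-4-one
Product: 11 (2S,3R)-5,7-dihydroxy-3-[(2S,3S)-5-hydroxy-7-methoxy-2-(4-methoxyphenyl)-4-oxochroman-3-yl]-2-(4-methoxyphenyl)chroman-4-one
Conditions: H2 (1 atm), Pd/C (10 wt% Pd), EtOAc, 20 °C, 2 h
Reagents that add atoms: none
Why: Neutral hydrogenolysis cleaves the two benzyl ethers without acid or base, so neither the enolisable C3/C3'' centres nor the retro-Michael-labile C2/C2'' centres are disturbed.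

## Compound list

1 | 1-(2,6-dihydroxy-4-methoxyphenyl)ethan-1-one | CC(=O)c1c(O)cc(OC)cc1O | starting material
2 | 1-[2,6-bis(allyloxy)-4-methoxyphenyl]ethan-1-one | CC(=O)c1c(OCC=C)cc(OC)cc1OCC=C | intermediate
3 | 1-[2,4-bis(benzyloxy)-6-hydroxyphenyl]ethan-1-one | CC(=O)c1c(O)cc(OCc2ccccc2)cc1OCc1ccccc1 | starting material
4 | 1-[2,6-bis(allyloxy)-4-methoxyphenyl]-2-iodoethan-1-one | O=C(CI)c1c(OCC=C)cc(OC)cc1OCC=C | intermediate (not isolated)
5 | 1-[2,4-bis(benzyloxy)-6-hydroxyphenyl]-4-[2,6-bis(allyloxy)-4-methoxyphenyl]butane-1,4-dione | O=C(CCC(=O)c1c(OCC=C)cc(OC)cc1OCC=C)c1c(O)cc(OCc2ccccc2)cc1OCc1ccccc1 | intermediate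
6 | 4-methoxybenzaldehyde | COc1ccc(C=O)cc1 | starting material
7 | (2E,3E)-1-[2,4-bis(benzyloxy)-6-hydroxyphenyl]-4-[2,6-bis(allyloxy)-4-methoxyphenyl]-2,3-bis[(4-methoxyphenyl)methylidene]butane-1,4-dione | COc1ccc(/C=C(/C(=O)c2c(OCC=C)cc(OC)cc2OCC=C)C(=C/c2ccc(OC)cc2)\C(=O)c2c(O)cc(OCc3ccccc3)cc2OCc2ccccc2)cc1 | intermediate
8 | (2S,3R)-5,7-bis(benzyloxy)-3-{(1E)-3-[2,6-bis(allyloxy)-4-methoxyphenyl]-1-(4-methoxyphenyl)-3-oxoprop-1-en-2-yl}-2-(4-methoxyphenyl)chroman-4-one | COc1ccc([C@H]2Oc3cc(OCc4ccccc4)cc(OCc4ccccc4)c3C(=O)[C@@H]2/C(=C\c2ccc(OC)cc2)C(=O)c2c(OCC=C)cc(OC)cc2OCC=C)cc1 | intermediate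
9 | (2S,3R)-5,7-bis(benzyloxy)-3-[(1E)-3-(2,6-dihydroxy-4-methoxyphenyl)-1-(4-methoxyphenyl)-3-oxoprop-1-en-2-yl]-2-(4-methoxyphenyl)chroman-4-one | COc1ccc([C@H]2Oc3cc(OCc4ccccc4)cc(OCc4ccccc4)c3C(=O)[C@@H]2/C(=C\c2ccc(OC)cc2)C(=O)c2c(O)cc(OC)cc2O)cc1 | intermediate (not isolated)
10 | (2S,3R)-5,7-bis(benzyloxy)-3-[(2S,3S)-5-hydroxy-7-methoxy-2-(4-methoxyphenyl)-4-oxochroman-3-yl]-2-(4-methoxyphenyl)chroman-4-one | COc1ccc([C@H]2Oc3cc(OCc4ccccc4)cc(OCc4ccccc4)c3C(=O)[C@@H]2[C@@H]2C(=O)c3c(O)cc(OC)cc3O[C@@H]2c2ccc(OC)cc2)cc1 | intermediate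
11 | (2S,3R)-5,7-dihydroxy-3-[(2S,3S)-5-hydroxy-7-methoxy-2-(4-methoxyphenyl)-4-oxochroman-3-yl]-2-(4-methoxyphenyl)chroman-4-one (CNP0184936.3) | COc1ccc([C@H]2Oc3cc(O)cc(O)c3C(=O)[C@@H]2[C@@H]2C(=O)c3c(O)cc(OC)cc3O[C@@H]2c2ccc(OC)cc2)cc1 | target

## Step count and risks

Total steps: 6. Longest linear sequence: 6 (1 → 2 → 5 → 7 → 8 → 10 → 11; compounds 3 and 6 are bought).

Most likely to fail, step 5: the kinetic cis protonation may be only partly selective, and catalyst and substrate may be mismatched at C2''. The fallback separates ring closure from the setting of C3''. It sets out from 9 (made from 8 as in step 5), which is closed with the 2''S-selective squaramide of that step at 0 °C without regard to C3'' to give 10 mixed with its C3'' epimer, (2S,3R)-5,7-bis(benzyloxy)-3-[(2S,3R)-5-hydroxy-7-methoxy-2-(4-methoxyphenyl)-4-oxochroman-3-yl]-2-(4-methoxyphenyl)chroman-4-one F1. The mixture is acetylated at the 5''-hydroxyl (Ac2O, pyridine, 0 °C) to the 5''-O-acetate of F1, F2, together with the acetate of 10. The acetoxy group makes the unit-B ketone the more acidic one (the unit-A ketone carries two alkoxy donors), so LiN(SiMe3)2 (1.0 equiv, THF, −78 °C) forms the unit-B enolate selectively and erases C3''. Quenching at −78 °C with 2,6-di-tert-butyl-4-methylphenol protonates anti to the 2''-aryl group and converges the material on the cis 5''-O-acetate of 10, F3. Ammonia in methanol at 0 °C removes the acetate and the route is rejoined at 10.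

Second, step 4: enantioselectivity or conversion may be poor on this new substrate class. The fallback is resolution with recycling. It sets out from 7, which is cyclised without chiral control (NaOAc, EtOH, 40 °C) to racemic trans material. Preparative chromatography on an amylose tris(3,5-dimethylphenylcarbamate) phase separates 8 from its enantiomer, (2R,3S)-5,7-bis(benzyloxy)-3-{(1E)-3-[2,6-bis(allyloxy)-4-methoxyphenyl]-1-(4-methoxyphenyl)-3-oxoprop-1-en-2-yl}-2-(4-methoxyphenyl)chroman-4-one F4. F4 is racemised through 7 with catalytic DBU (retro-oxa-Michael and reclosure) and resolved again, and the route is rejoined at 8.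

Third, step 2: the dianion alkylation may suffer from proton transfer or over-alkylation. The fallback builds the diketone by acyl-anion chemistry instead. It sets out from 2, which is α-methylenated (paraformaldehyde, diisopropylammonium trifluoroacetate, THF, reflux) to the aryl vinyl ketone 1-[2,6-bis(allyloxy)-4-methoxyphenyl]prop-2-en-1-one F5. A Stetter reaction (3-benzyl-5-(2-hydroxyethyl)-4-methylthiazolium chloride 20 mol %, Et3N, dioxane, 70 °C) with 2,4-bis(benzyloxy)-6-hydroxybenzaldehyde F6 (one step from 2,4,6-trihydroxybenzaldehyde with benzyl bromide and K2CO3) adds the acyl anion equivalent to the enone and gives 5 directly, where the route is rejoined.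

Further compounds

F1 | step 5 | (2S,3R)-5,7-bis(benzyloxy)-3-[(2S,3R)-5-hydroxy-7-methoxy-2-(4-methoxyphenyl)-4-oxochroman-3-yl]-2-(4-methoxyphenyl)chroman-4-one | COc1ccc([C@H]2Oc3cc(OCc4ccccc4)cc(OCc4ccccc4)c3C(=O)[C@@H]2[C@H]2C(=O)c3c(O)cc(OC)cc3O[C@@H]2c2ccc(OC)cc2)cc1
F2 | step 5 | (2S,3R)-3-[(2S,3R)-5-acetoxy-7-methoxy-2-(4-methoxyphenyl)-4-oxochroman-3-yl]-5,7-bis(benzyloxy)-2-(4-methoxyphenyl)chroman-4-one | COc1ccc([C@H]2Oc3cc(OCc4ccccc4)cc(OCc4ccccc4)c3C(=O)[C@@H]2[C@H]2C(=O)c3c(OC(C)=O)cc(OC)cc3O[C@@H]2c2ccc(OC)cc2)cc1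
F3 | step 5 | (2S,3R)-3-[(2S,3S)-5-acetoxy-7-methoxy-2-(4-methoxyphenyl)-4-oxochroman-3-yl]-5,7-bis(benzyloxy)-2-(4-methoxyphenyl)chroman-4-one | COc1ccc([C@H]2Oc3cc(OCc4ccccc4)cc(OCc4ccccc4)c3C(=O)[C@@H]2[C@@H]2C(=O)c3c(OC(C)=O)cc(OC)cc3O[C@@H]2c2ccc(OC)cc2)cc1
F4 | step 4 | (2R,3S)-5,7-bis(benzyloxy)-3-{(1E)-3-[2,6-bis(allyloxy)-4-methoxyphenyl]-1-(4-methoxyphenyl)-3-oxoprop-1-en-2-yl}-2-(4-methoxyphenyl)chroman-4-one | COc1ccc([C@@H]2Oc3cc(OCc4ccccc4)cc(OCc4ccccc4)c3C(=O)[C@H]2/C(=C\c2ccc(OC)cc2)C(=O)c2c(OCC=C)cc(OC)cc2OCC=C)cc1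
F5 | step 2 | 1-[2,6-bis(allyloxy)-4-methoxyphenyl]prop-2-en-1-one | C=CC(=O)c1c(OCC=C)cc(OC)cc1OCC=C
F6 | step 2 | 2,4-bis(benzyloxy)-6-hydroxybenzaldehyde | O=Cc1c(O)cc(OCc2ccccc2)cc1OCc1ccccc1
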